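Count how often each free catalyst turns over in this flask.

| flask | left-handed substrate | right-handed substrate | reagent | free catalyst | impurity | temperature | remark | time |
|---|---|---|---|---|---|---|---|---|
| eta | 0.50 M | 0.50 M | 1.5 M | 48 mM | 70 mM | 25 °C | the very flask that is asked about, followed so far |  |
| delta | 0.50 M | 0.50 M | 1.5 M | 48 mM | 47 mM | 20 °C | run made earlier |  |
| flask | 0.50 M | 0.50 M | 1.50 M | 48 mM | 70 mM | 25 °C |  | 5.0 h |

| run | time / h | left-handed product / % |
|---|---|---|
| eta | 0.833 | 7.8 |
| eta | 1.50 | 8.5 |
| eta | 2.50 | 7.5 |
| eta | 3.00 | 8.8 |
| delta | 0.667 | 7.6 |
| delta | 2.00 | 14.3 |
| delta | 3.00 | 14.6 |
| delta | 5.00 | 18.5 |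

(standard deviation of a reading: 0.5 percentage points)

- red: change nothing and wait 1.5 h more
- teal: at 5.0 h add free catalyst, 100% of the amount charged, then wait 1.5 h
- grey: at 5.0 h take out 90% of the left-handed product then present, then wait 1.5 h
- green: at 5.0 h raise the temperature by 10 K, then wait 1.5 h

- free catalyst is single-handed; left-handed substrate and right-handed substrate are mirror images of each other, charged as a racemate, each of them at the stated concentration
- left-handed product that was removed still counts
- additions bring no volume worth counting

1. left-handed product, in percent of the left-handed substrate and right-handed substrate together first charged, at 5.0 h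
2. which option adds most left-handed product ("none" when 2 percentage points or less is all one gets) (red / teal / grey / green / none)
3. left-handed product present, with what was taken out counted in, in percent of the left-handed substrate and right-handed substrate together first charged, after teal
4. left-handed product present, with what was taken out counted in, in percent of the left-handed substrate and right-handed substrate together first charged, after grey

In the first instants of the eta run, which is this flask followed so far, free catalyst works beside 70 mM of impurity, more than its own 48 mM. I take it that impurity removes catalyst, one for one, while the catalyst works. The middle of the eta run is short: the reading at 0.833 h already stands at 7.8%. Then the eta run stops, with 7.5% at 2.50 h and 8.8% at 3.00 h, a wander without trend against a scatter of 0.5 percentage points. This is no ceiling, because the colder delta run, with 47 mM of impurity, reached 18.5%, more.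

The mean of the eta readings is 8.15% of the substrates together. That makes 1.70 left-handed product per free catalyst charged at this charge of impurity, which I call the turnover count, the field's turnover number.

So at 5.0 h I expect this flask to hold 8.15%. With the catalyst lost, I expect red, grey and green each to gain less than 2 points, and grey to stay at 8.15%. Teal differs: by my one-for-one count, impurity left after the first charge is 22.0 mM, less than the added dose, so 26.0 mM of the dose should survive. Even at the same turnover count, teal reaches 16.3%, which I take as a floor.

The forecast says 8.2%, teal as best, 23% after teal and 8.4% after grey: “This points to catalyst death rather than equilibrium or product inhibition.”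

The flask gives 8.47%, teal as best with a gain of 22 points, 30.8% after teal and 8.47% after grey. The forecast for teal stands 7.8 points low.

    free catalyst + left-handed substrate ⇌ catalyst intermediate A (K = 2.20 /M, k = 49.0 /M/h, Ea = 51.0 kJ/mol, ΔH = 14.0 kJ/mol)
    free catalyst + right-handed substrate ⇌ catalyst intermediate B (K = 1.30 /M, k = 68.0 /M/h, Ea = 54.0 kJ/mol, ΔH = −61.0 kJ/mol)
    reagent + catalyst intermediate A → free catalyst + left-handed product (k = 22.0 /M/h, Ea = 56.0 kJ/mol)
    reagent + catalyst intermediate B → free catalyst + right-handed product (k = 8.90 /M/h, Ea = 65.0 kJ/mol)
    left-handed substrate ⇌ right-handed substrate (k = 0.590 /h, Ea = 90.0 kJ/mol)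
    free catalyst + impurity → spent catalyst (k = 180 /M/h, Ea = 66.0 kJ/mol)
    (constants at 25 °C)

In this flask the first charge gave 1.76 turnovers, beside the 1.70 read from the eta run. The teal dose gave 4.65 per catalyst added, more than the first charge, so the count read from the eta run does not carry over to the teal dose. A neighbouring flask holds 0.029 M of free catalyst, less than its 70 mM of impurity. The turnover count promises 4.92% in that neighbouring flask, and it gives 4.13%.

(The runs are simulated for substances that don't exist, and the scatter is random.)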